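**Plan**

- Ring labels: A is the 3,4-dihydroxy-5-aryloxyphenyl ring (C1 carries the bridge to D, C3 the ether oxygen, C4 and C5 the hydroxyls), B the 1,4-phenylene, C the 2-aryloxy-3,4-dihydroxyphenyl ring, D the 1,2-phenylene.
- Retrosynthesis: the ring C methyl ethers are cleaved last and the ring A C5–OH is traced back to C5–H (phenol ortho-oxygenation). The 17-membered ring is then cut at the ring A C3–O(ring B) aryl ether bond.
- The open chain is cut at the two CH2–CH2 bridges (B–C by Heck, A–D by Wittig, both hydrogenated) and at the ring C–O–ring D ether (SNAr).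
- Enabling feature: C3 of ring A is ortho to the phenolic oxygen at C4, which is para to the chain at C1, and the ether oxygen is the phenolic oxygen of para-alkyl ring B. This is the bond that oxidative C–O coupling of two para-alkylphenols forms. Temporary ortho halogens (Br2 on ring A, Cl2 on ring B) direct the coupling and are removed afterwards.
- Forward order: ring C vinylphenol, C–O–D ether, A–D stilbene, B–C stilbene, saturation and debenzylation, dibromination of ring A, anodic macrocyclisation (the only ring closed in the route), dehalogenation, ring A hydroxylation, demethylation.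
- Stereochemistry: the target has no stereocentre, so there is nothing to set.

Key step: step 7

Remark: the SMILES carries no stereodescriptor and the molecule has no stereogenic centre. The macrocycle is assumed to be conformationally mobile (no stable planar chirality), so it is made as the achiral compound.

**Route**

Step 1
Reactants: 1 2-hydroxy-3,4-dimethoxybenzaldehyde
Product: 2 6-ethenyl-2,3-dimethoxyphenol
Conditions: Ph3PCH3Br (2.5 equiv), KOtBu (3.5 equiv), THF, 0 °C to rt
Reagents that add atoms: methyltriphenylphosphonium bromide, C[P+](c1ccccc1)(c1ccccc1)c1ccccc1.[Br-]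
Why: Wittig methylenation with excess ylide tolerates the deprotonated ortho-phenol and turns the formyl group into the vinyl group that later becomes the ring B–ring C bridge; no stereocentre is formed.

Step 2
Reactants: 2 6-ethenyl-2,3-dimethoxyphenol; 3 2-fluorobenzaldehyde
Product: 4 2-(6-ethenyl-2,3-dimethoxyphenoxy)benzaldehyde
Conditions: K2CO3, BHT (cat.), DMF, 100 °C
Reagents that add atoms: none
Why: SNAr (addition–elimination) of the phenoxide on the fluoroarene activated by its ortho formyl group should build the ring C–O–ring D ether and leave the formyl group on ring D as the handle for the second bridge, with the inhibitor guarding the styrene against thermal polymerisation.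

Step 3
Reactants: 4 2-(6-ethenyl-2,3-dimethoxyphenoxy)benzaldehyde; 5 [4-(benzyloxy)benzyl]triphenylphosphonium chloride
Product: 7 1-{2-[4-(benzyloxy)phenyl]ethenyl}-2-(6-ethenyl-2,3-dimethoxyphenoxy)benzene (E/Z mixture), via [4-(benzyloxy)benzylidene]triphenylphosphorane 6 (not isolated)
Conditions: KOtBu, THF, 0 °C; then 4, 0 °C to rt
Reagents that add atoms: none
Why: Wittig olefination of the aryl aldehyde with the semistabilised benzylic ylide should give the ring A–ring D stilbene as an E/Z mixture, which is acceptable because this double bond is hydrogenated in step 5.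

Step 4
Reactants: 7 1-{2-[4-(benzyloxy)phenyl]ethenyl}-2-(6-ethenyl-2,3-dimethoxyphenoxy)benzene; 8 4-bromo-2,6-dichlorophenol
Product: 9 4-[(E)-2-(2-{2-[2-(4-benzyloxyphenyl)ethenyl]phenoxy}-3,4-dimethoxyphenyl)ethenyl]-2,6-dichlorophenol
Conditions: Pd(OAc)2 (cat.), P(o-tol)3 (cat.), Et3N, DMF, 100 °C
Reagents that add atoms: none
Why: Mizoroki–Heck arylation should occur at the terminal vinyl group (far more reactive than the 1,2-disubstituted stilbene) with oxidative addition at C–Br and not at the hindered C–Cl bonds, giving the E-stilbene with the free phenol tolerated as its ammonium phenoxide.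

Step 5
Reactants: 9 4-[(E)-2-(2-{2-[2-(4-benzyloxyphenyl)ethenyl]phenoxy}-3,4-dimethoxyphenyl)ethenyl]-2,6-dichlorophenol
Product: 10 2,6-dichloro-4-[2-(2-{2-[2-(4-hydroxyphenyl)ethyl]phenoxy}-3,4-dimethoxyphenyl)ethyl]phenol
Conditions: H2 (1 atm), 10% Pd/C, EtOAc, rt, no base
Reagents that add atoms: none
Why: Heterogeneous catalytic hydrogenation should saturate both stilbene double bonds and hydrogenolyse the benzyl ether, while the aryl chlorides are expected to survive because hydrodechlorination on palladium is slow in a neutral medium without an HCl acceptor.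

Step 6
Reactants: 10 2,6-dichloro-4-[2-(2-{2-[2-(4-hydroxyphenyl)ethyl]phenoxy}-3,4-dimethoxyphenyl)ethyl]phenol
Product: 11 2,6-dibromo-4-{2-[2-(6-{2-(3,5-dichloro-4-hydroxyphenyl)ethyl}-2,3-dimethoxyphenoxy)phenyl]ethyl}phenol
Conditions: NBS (2.05 equiv), i-Pr2NH (cat.), CH2Cl2, 0 °C
Reagents that add atoms: N-bromosuccinimide (NBS), O=C1CCC(=O)N1Br
Why: Amine-catalysed electrophilic ortho-bromination of phenols with NBS should brominate both ortho positions of ring A, the only phenol with open ortho sites, since ring B is fully substituted and the ether-only rings C and D react much more slowly under these non-acidic conditions.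

Step 7
Reactants: 11 2,6-dibromo-4-{2-[2-(6-{2-(3,5-dichloro-4-hydroxyphenyl)ethyl}-2,3-dimethoxyphenoxy)phenyl]ethyl}phenol
Product: 13 macrocyclic diaryl ether (ring A 5-bromo-4-hydroxy; ring B 3,5-dichloro; ring C 3,4-dimethoxy), via macrocyclic 2-aryloxy-6-bromo-4-methoxycyclohexa-2,5-dienone 12 (not isolated)
Conditions: constant-current electrolysis (undivided cell, glassy-carbon anode, Pt cathode, ca. 2.2 F/mol), LiClO4, MeOH, 1 mM, rt; then Zn, AcOH, rt
Reagents that add atoms: none
Why: Anodic two-electron oxidation of the 2,6-dibromophenol(ate) of ring A should give a phenoxonium ion whose brominated ortho carbon is attacked by the acidic 2,6-dichlorophenol oxygen of ring B; loss of bromide from the 6-aryloxy-6-bromodienone and capture of the resulting cation by methanol at the para carbon give dienone 12, which zinc reduces to phenol 13 with loss of methanol. The closest known reaction type is the anodic (or thallium(III)-mediated) oxidative coupling of ortho,ortho'-dihalophenols to ortho-aryloxyphenols with zinc work-up, established for isodityrosine-type diaryl ethers, macrocyclic ones included. The one ring closed is the 17-membered macrocycle, by intramolecular C–O bond formation (ipso attack at C–Br of the oxidised ring A, an addition–elimination that joins the two ends of the open chain) under high dilution. No stereocentre is created in 13; the quaternary carbon of 12 forms as a racemate and is erased on re-aromatisation. The step needs O–C and not C–C coupling, the direction ring B oxygen to ring A carbon, and no oxidation of the trialkoxy ring C: the four ortho halogens block C–C coupling, bromide is the better nucleofuge and the dibromophenol is expected to be the more readily oxidised ring, and halophenolates are oxidised at a much lower potential than an alkoxyarene. Capture by methanol alone gives a para-quinol ether that the zinc step returns to 11, so this side path costs conversion only.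

Step 8
Reactants: 13 macrocyclic diaryl ether (ring A 5-bromo-4-hydroxy; ring B 3,5-dichloro; ring C 3,4-dimethoxy)
Product: 14 macrocyclic monophenol (ring A 4-hydroxy with C5–H; ring B unsubstituted; ring C 3,4-dimethoxy)
Conditions: H2 (1 atm), 10% Pd/C, Et3N (5 equiv), MeOH–EtOAc, rt
Reagents that add atoms: none
Why: Palladium-catalysed hydrodehalogenation with a base as HX acceptor should remove the three auxiliary halogens (C–Br first, then the two C–Cl) and leave the diaryl and methyl ethers untouched.

Step 9
Reactants: 14 macrocyclic monophenol (ring A 4-hydroxy with C5–H; ring B unsubstituted; ring C 3,4-dimethoxy)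
Product: 16 ring-C 3,4-di-O-methyl ether of the target (ring A catechol free), via macrocyclic ring-A ortho-quinone 15 (not isolated)
Conditions: IBX (1.1 equiv), DMF, rt; then aq. Na2S2O4
Reagents that add atoms: 2-iodoxybenzoic acid (IBX), O=C1OI(=O)(O)c2ccccc12
Why: IBX-mediated ortho-oxygenation of an electron-rich phenol (aryloxy-iodine(V) intermediate, intramolecular oxygen delivery) can only take place at C5, the single free ortho position of ring A, and should give ortho-quinone 15, which dithionite reduces in the same flask to the catechol.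

Step 10
Reactants: 16 ring-C 3,4-di-O-methyl ether of the target
Product: 17 CNP0114693.0 (target)
Conditions: BBr3 (6 equiv), CH2Cl2, −78 °C to rt; then H2O
Reagents that add atoms: none
Why: Lewis-acid demethylation with BBr3 should cleave the two aryl methyl ethers of ring C through bromoborane–oxonium intermediates, whereas diaryl ethers are not cleaved under these conditions.

**Compound list**

1 | 2-hydroxy-3,4-dimethoxybenzaldehyde | O=Cc1ccc(OC)c(OC)c1O | starting material
2 | 6-ethenyl-2,3-dimethoxyphenol | C=Cc1ccc(OC)c(OC)c1O | intermediate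
3 | 2-fluorobenzaldehyde | O=Cc1ccccc1F | starting material
4 | 2-(6-ethenyl-2,3-dimethoxyphenoxy)benzaldehyde | O=Cc1ccccc1Oc1c(OC)c(OC)ccc1C=C | intermediate
5 | [4-(benzyloxy)benzyl]triphenylphosphonium chloride | [Cl-].c1ccc(cc1)COc1ccc(cc1)C[P+](c1ccccc1)(c1ccccc1)c1ccccc1 | starting material
6 | [4-(benzyloxy)benzylidene]triphenylphosphorane (not isolated) | c1ccc(cc1)COc1ccc(cc1)C=P(c1ccccc1)(c1ccccc1)c1ccccc1 | intermediate
7 | 1-{2-[4-(benzyloxy)phenyl]ethenyl}-2-(6-ethenyl-2,3-dimethoxyphenoxy)benzene, E/Z mixture | C=Cc1ccc(OC)c(OC)c1Oc1ccccc1C=Cc1ccc(OCc2ccccc2)cc1 | intermediate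
8 | 4-bromo-2,6-dichlorophenol | Oc1c(Cl)cc(Br)cc1Cl | starting material
9 | 4-[(E)-2-(2-{2-[2-(4-benzyloxyphenyl)ethenyl]phenoxy}-3,4-dimethoxyphenyl)ethenyl]-2,6-dichlorophenol, ring A–ring D alkene E/Z | Oc1c(Cl)cc(/C=C/c2ccc(OC)c(OC)c2Oc2ccccc2C=Cc2ccc(OCc3ccccc3)cc2)cc1Cl | intermediate
10 | 2,6-dichloro-4-[2-(2-{2-[2-(4-hydroxyphenyl)ethyl]phenoxy}-3,4-dimethoxyphenyl)ethyl]phenol | Oc1c(Cl)cc(CCc2ccc(OC)c(OC)c2Oc2ccccc2CCc2ccc(O)cc2)cc1Cl | intermediate
11 | 2,6-dibromo-4-{2-[2-(6-{2-(3,5-dichloro-4-hydroxyphenyl)ethyl}-2,3-dimethoxyphenoxy)phenyl]ethyl}phenol | Oc1c(Br)cc(CCc2ccccc2Oc2c(OC)c(OC)ccc2CCc2cc(Cl)c(O)c(Cl)c2)cc1Br | intermediate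
12 | macrocyclic 2-aryloxy-6-bromo-4-methoxycyclohexa-2,5-dienone (ring A dearomatised, racemic at C4, not isolated) | O=C1C(Br)=CC2(OC)C=C1Oc1c(Cl)cc(cc1Cl)CCc1ccc(OC)c(OC)c1Oc1ccccc1CC2 | intermediate
13 | macrocyclic diaryl ether (ring A 5-bromo-4-hydroxy; ring B 3,5-dichloro; ring C 3,4-dimethoxy) | Oc1c(Br)cc2cc1Oc1c(Cl)cc(cc1Cl)CCc1ccc(OC)c(OC)c1Oc1ccccc1CC2 | intermediate
14 | macrocyclic monophenol (ring A 4-hydroxy with C5–H; ring B unsubstituted; ring C 3,4-dimethoxy) | Oc1ccc2cc1Oc1ccc(cc1)CCc1ccc(OC)c(OC)c1Oc1ccccc1CC2 | intermediate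
15 | macrocyclic ring-A ortho-quinone (not isolated) | O=C1C=C2C=C(C1=O)Oc1ccc(cc1)CCc1ccc(OC)c(OC)c1Oc1ccccc1CC2 | intermediate
16 | ring-C 3,4-di-O-methyl ether of the target (ring A catechol free) | Oc1cc2cc(c1O)Oc1ccc(cc1)CCc1ccc(OC)c(OC)c1Oc1ccccc1CC2 | intermediate
17 | CNP0114693.0 | Oc1cc2cc(c1O)Oc1ccc(cc1)CCc1ccc(O)c(O)c1Oc1ccccc1CC2 | target

**Summary**

Total step count: 10. Longest linear sequence: 10 steps (from compound 1).

Steps most likely to fail:

1. Step 7. The ring closure may lose to capture of the oxidised ring A by methanol, to intermolecular coupling, or to coupling in the reverse direction (ring A oxygen onto ring B). The fallback sets out from 4 and comes back to the route at 17; it closes the macrocycle at the ring A–ring D bridge instead of at the ether. Chan–Lam coupling of commercial 3-hydroxy-4,5-dimethoxybenzaldehyde with 4-bromophenylboronic acid (Cu(OAc)2, pyridine, 4 Å MS, CH2Cl2, air) should give 3-(4-bromophenoxy)-4,5-dimethoxybenzaldehyde F1, which already holds the ring A–O–ring B ether. Heck coupling of F1 with the vinyl group of 4 (Pd(OAc)2, P(o-tol)3, Et3N, DMF) should give the stilbene dialdehyde F2. Selective alkene hydrogenation (H2, Pd/C poisoned with Ph2S, EtOAc) should give the saturated dialdehyde F3. Intramolecular McMurry coupling (TiCl4, Zn, pyridine, THF, reflux, slow addition) should give the macrocyclic stilbene F4. Hydrogenation (H2, Pd/C) should give the tetramethyl ether F5, and BBr3 in CH2Cl2 should give 17.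

2. Step 5. Hydrogenolysis of the ring B C–Cl bonds may compete with debenzylation and alkene saturation. The fallback sets out from 9 and comes back at 10. Diimide reduction of both double bonds (2-nitrobenzenesulfonyl hydrazide, Et3N, CH2Cl2, rt) should give the saturated benzyl ether F6. Lewis-acid debenzylation with a cation scavenger (BCl3, pentamethylbenzene, CH2Cl2, −78 °C) should then give 10 without any reducing metal.

3. Step 9. The ortho-quinone may be over-oxidised or may tautomerise and decompose before it is reduced. The fallback sets out from 14 and comes back at 16. Magnesium-mediated ortho-formylation (MgCl2, Et3N, paraformaldehyde, MeCN, reflux) at the single free ortho position should give the macrocyclic salicylaldehyde F7. Dakin oxidation (H2O2, aq. NaOH, then acid) should convert the formyl group into the second hydroxyl and give 16.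

**Further compounds**

F1 | step 7 | 3-(4-bromophenoxy)-4,5-dimethoxybenzaldehyde | O=Cc1cc(OC)c(OC)c(Oc2ccc(Br)cc2)c1
F2 | step 7 | 2-[6-[(E)-2-[4-(5-formyl-2,3-dimethoxyphenoxy)phenyl]ethenyl]-2,3-dimethoxyphenoxy]benzaldehyde | O=Cc1ccccc1Oc1c(OC)c(OC)ccc1/C=C/c1ccc(Oc2cc(C=O)cc(OC)c2OC)cc1
F3 | step 7 | 2-[6-[2-[4-(5-formyl-2,3-dimethoxyphenoxy)phenyl]ethyl]-2,3-dimethoxyphenoxy]benzaldehyde | O=Cc1ccccc1Oc1c(OC)c(OC)ccc1CCc1ccc(Oc2cc(C=O)cc(OC)c2OC)cc1
F4 | step 7 | macrocyclic stilbene, tetra-O-methyl, ring A–ring D bridge as CH=CH (E/Z) | COc1cc2cc(c1OC)Oc1ccc(cc1)CCc1ccc(OC)c(OC)c1Oc1ccccc1C=C2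
F5 | step 7 | tetra-O-methyl ether of the target | COc1cc2cc(c1OC)Oc1ccc(cc1)CCc1ccc(OC)c(OC)c1Oc1ccccc1CC2
F6 | step 5 | 4-[2-(2-{2-[2-(4-benzyloxyphenyl)ethyl]phenoxy}-3,4-dimethoxyphenyl)ethyl]-2,6-dichlorophenol | Oc1c(Cl)cc(CCc2ccc(OC)c(OC)c2Oc2ccccc2CCc2ccc(OCc3ccccc3)cc2)cc1Cl
F7 | step 9 | macrocyclic salicylaldehyde (ring A 4-hydroxy-5-formyl; ring C 3,4-dimethoxy) | O=Cc1cc2cc(c1O)Oc1ccc(cc1)CCc1ccc(OC)c(OC)c1Oc1ccccc1CC2
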